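Ring C is cut at C4–C3 and O1–C2. The key step exploits the polarity of ring C: O1 sits on benzylic C2, which carries the 4-oxygenated aryl ring B, and the oxygenated C3 adjoins C4 on ring A. This is the pattern left when a ring A ortho-quinone methide adds to a donor styrene. One enantioselective three-component hetero-[4+2] reaction of salicylaldehyde 9, trimethyl orthoformate 15 and (E)-enol acetate 14 would form both bonds, close ring C and set C2 and C3. Aldehyde 9 already carries the 1,1-dimethylallyl group between two MOM ethers and leaves free only the phenol para to it. C4 is oxidised to the ketone afterwards.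

Key step: step 10

Remark: atom labels O1, C2, C3, C4 and rings A, B, C follow flavonoid numbering.
Assumption: the sense of induction of the chiral acid cannot be predicted, so whichever enantiomer of the catalyst delivers 18 as drawn is to be used.

Step 1
Reactants: 1 2,4,6-trihydroxybenzaldehyde
Product: 2 2,6-dihydroxy-4-(methoxymethoxy)benzaldehyde
Conditions: MOMCl (1.0 equiv), i-Pr2NEt (1.1 equiv), THF, −10 → 0 °C
Reagents that add atoms: chloromethyl methyl ether, COCCl
Why: Williamson-type MOM ether formation, in which the 4-hydroxyl reacts first because it is the most acidic (a vinylogous carboxylic acid) and is not tied up in the hydrogen bond to the formyl group.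

Step 2
Reactants: 2 2,6-dihydroxy-4-(methoxymethoxy)benzaldehyde; 3 prenyl bromide
Product: 4 2-hydroxy-4-(methoxymethoxy)-6-[(3-methylbut-2-en-1-yl)oxy]benzaldehyde
Conditions: K2CO3 (1.2 equiv), acetone, rt
Reagents that add atoms: none
Why: Williamson etherification of the monophenoxide, which should stop after one alkylation because the remaining hydroxyl is then locked in the hydrogen bond to the formyl group.

Step 3
Reactants: 4 2-hydroxy-4-(methoxymethoxy)-6-[(3-methylbut-2-en-1-yl)oxy]benzaldehyde
Product: 5 2-[(tert-butyldimethylsilyl)oxy]-4-(methoxymethoxy)-6-[(3-methylbut-2-en-1-yl)oxy]benzaldehyde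
Conditions: TBSCl, imidazole, DMF, rt
Reagents that add atoms: tert-butyldimethylsilyl chloride, CC(C)(C)[Si](C)(C)Cl
Why: Silyl ether formation marks the phenol that must be free in 9, because the coming rearrangement liberates the other, hindered phenol, which must end up protected.

Step 4
Reactants: 5 2-[(tert-butyldimethylsilyl)oxy]-4-(methoxymethoxy)-6-[(3-methylbut-2-en-1-yl)oxy]benzaldehyde
Product: 7 6-[(tert-butyldimethylsilyl)oxy]-2-hydroxy-4-(methoxymethoxy)-3-(2-methylbut-3-en-2-yl)benzaldehyde, via ortho-dienone 6 (not isolated)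
Conditions: Eu(fod)3 [europium tris(6,6,7,7,8,8,8-heptafluoro-2,2-dimethyloctane-3,5-dionate)] (10 mol %), CHCl3, 60 °C
Reagents that add atoms: none
Why: Lewis acid-catalysed aromatic Claisen rearrangement, in which chelation of europium between the formyl and ether oxygens lets the [3,3] shift run at 60 °C to the only free ortho position, so that dienone 6 should tautomerise to the 1,1-dimethylallyl phenol before a Cope shift to the para position can compete.

Step 5
Reactants: 7 6-[(tert-butyldimethylsilyl)oxy]-2-hydroxy-4-(methoxymethoxy)-3-(2-methylbut-3-en-2-yl)benzaldehyde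
Product: 8 6-[(tert-butyldimethylsilyl)oxy]-2,4-bis(methoxymethoxy)-3-(2-methylbut-3-en-2-yl)benzaldehyde
Conditions: NaH, THF, 0 °C; then MOMCl, 0 °C → rt
Reagents that add atoms: chloromethyl methyl ether, COCCl
Why: Williamson-type MOM ether formation on the sodium phenoxide of the only free hydroxyl, for which the small, very reactive electrophile should overcome the hindrance of the neighbouring tert-alkyl group.

Step 6
Reactants: 8 6-[(tert-butyldimethylsilyl)oxy]-2,4-bis(methoxymethoxy)-3-(2-methylbut-3-en-2-yl)benzaldehyde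
Product: 9 2-hydroxy-4,6-bis(methoxymethoxy)-5-(2-methylbut-3-en-2-yl)benzaldehyde
Conditions: n-Bu4NF, AcOH, THF, 0 °C
Reagents that add atoms: none
Why: Fluoride-mediated desilylation, fast for an aryl silyl ether ortho to a formyl group, which under acetic acid buffering should leave the MOM acetals, the aldehyde and the alkene untouched.

Step 7
Reactants: 10 eugenol
Product: 11 4-allyl-2-methoxy-1-(methoxymethoxy)benzene
Conditions: MOMCl, i-Pr2NEt, CH2Cl2, 0 °C → rt
Reagents that add atoms: chloromethyl methyl ether, COCCl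
Why: Williamson-type MOM ether formation on an unhindered phenol, chosen so that all three phenol protecting groups fall in the one acidic final step.

Step 8
Reactants: 11 4-allyl-2-methoxy-1-(methoxymethoxy)benzene
Product: 13 2-[3-methoxy-4-(methoxymethoxy)phenyl]acetaldehyde, via diol 12 (not isolated)
Conditions: K2OsO4·2H2O (1 mol %), NaIO4 (4 equiv), 2,6-lutidine, dioxane/H2O, rt
Reagents that add atoms: sodium periodate, [Na+].[O-]I(=O)(=O)=O
Why: Lemieux–Johnson oxidation, in which osmium-catalysed dihydroxylation to diol 12 and periodate glycol cleavage in the same flask give the arylacetaldehyde under near-neutral conditions that spare the electron-rich ring.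

Step 9
Reactants: 13 2-[3-methoxy-4-(methoxymethoxy)phenyl]acetaldehyde
Product: 14 (E)-2-[3-methoxy-4-(methoxymethoxy)phenyl]ethenyl acetate
Conditions: Ac2O, KOAc, 120 °C; E isomer isolated by chromatography (AgNO3-impregnated silica if needed)
Reagents that add atoms: acetic anhydride, CC(=O)OC(C)=O
Why: Enol acetate formation by acetate-mediated enolisation and O-acylation of the readily enolised arylacetaldehyde, expected to give an E/Z mixture from which the conjugated E isomer needed for a trans outcome is separated.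

Step 10
Reactants: 9 2-hydroxy-4,6-bis(methoxymethoxy)-5-(2-methylbut-3-en-2-yl)benzaldehyde; 14 (E)-2-[3-methoxy-4-(methoxymethoxy)phenyl]ethenyl acetate (1.5 equiv); 15 trimethyl orthoformate (1.5 equiv)
Product: 18 (2R,3S,4R)-4-methoxy-2-[3-methoxy-4-(methoxymethoxy)phenyl]-5,7-bis(methoxymethoxy)-6-(2-methylbut-3-en-2-yl)-3,4-dihydro-2H-chromen-3-yl acetate, via dimethyl acetal 16 (not isolated), via methoxy ortho-quinone methide 17 (not isolated)
Conditions: 3,3′-bis(2,4,6-triisopropylphenyl)-1,1′-binaphthalene-2,2′-diyl N-triflylphosphoramide (10 mol %, the enantiomer that gives the (2R,3S,4R)-chroman), 5 Å MS, PhMe, −20 → 0 °C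
Reagents that add atoms: none
Why: Proposed new method: the orthoformate converts 9 into acetal 16, which the chiral acid ionises with loss of methanol to the push-pull methoxy ortho-quinone methide 17, held as a hydrogen-bonded ion pair with the phosphoramide anion, and 17 then adds 14 in an asynchronous inverse-demand hetero-[4+2] cycloaddition. The closest known reaction types are the achiral-acid three-component union of salicylaldehydes, orthoformates and styrenes or enol ethers to 4-alkoxychromans and chiral phosphoric acid-catalysed ortho-quinone methide cycloadditions, neither shown as an enantioselective reaction of an aryl enol acetate. Ring C closes in the cycloaddition itself: the acetoxy-bearing carbon attacks the methide carbon (C4–C3) while charge builds at the benzylic carbon, which the dienone oxygen captures (O1–C2), at the stepwise limit a 6-exo-trig capture of a para-quinone-methide-like cation. C2 and C3 should come out trans because the E alkene adds suprafacially (a stepwise closure would also place aryl and acetoxy equatorial), C4 is expected 2,4-cis as is usual for these additions and is erased in step 11, and the absolute configuration at C2 and C3 rests only on face selection inside the chiral ion pair. The step needs regioselectivity, secured by the 4-alkoxyaryl group being a far better donor than acetoxy, chemoselectivity for the enol acetate over the unactivated vinyl group, secured by the large nucleophilicity gap, and enantioselectivity, which only the confined anion can supply; the MOM acetals should tolerate the anhydrous acid at low temperature.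

Step 11
Reactants: 18 (2R,3S,4R)-4-methoxy-2-[3-methoxy-4-(methoxymethoxy)phenyl]-5,7-bis(methoxymethoxy)-6-(2-methylbut-3-en-2-yl)-3,4-dihydro-2H-chromen-3-yl acetate
Product: 20 (2R,3R)-2-[3-methoxy-4-(methoxymethoxy)phenyl]-5,7-bis(methoxymethoxy)-6-(2-methylbut-3-en-2-yl)-4-oxo-3,4-dihydro-2H-chromen-3-yl acetate, via hemiketal 19 (not isolated)
Conditions: DDQ (1.5 equiv), CH2Cl2/pH 7 phosphate buffer (10:1), 0 °C → rt
Reagents that add atoms: water, O
Why: Oxidative cleavage of an electron-rich benzylic ether (the reaction type by which DDQ removes p-methoxybenzyl ethers), in which hydride abstraction from the pseudo-axial C4–H gives an oxocarbenium ion stabilised by O1 and the 5- and 7-alkoxy groups, water adds to give hemiketal 19, and loss of methanol leaves the ketone without touching C2 or C3.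

Step 12
Reactants: 20 (2R,3R)-2-[3-methoxy-4-(methoxymethoxy)phenyl]-5,7-bis(methoxymethoxy)-6-(2-methylbut-3-en-2-yl)-4-oxo-3,4-dihydro-2H-chromen-3-yl acetate
Product: 21 (2R,3R)-3,5,7-trihydroxy-2-(4-hydroxy-3-methoxyphenyl)-6-(2-methylbut-3-en-2-yl)-2,3-dihydro-4H-chromen-4-one
Conditions: HCl (about 1.5 M) in MeOH, 40 °C
Reagents that add atoms: none
Why: Acid-catalysed acetal methanolysis of the three MOM ethers with concurrent acid-catalysed transesterification of the 3-acetate, the base-free way to unmask a base-sensitive dihydroflavonol, under which the thermodynamically preferred 2,3-trans arrangement should persist.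

Compound list
1 | 2,4,6-trihydroxybenzaldehyde | O=Cc1c(O)cc(O)cc1O | starting material
2 | 2,6-dihydroxy-4-(methoxymethoxy)benzaldehyde | O=Cc1c(O)cc(OCOC)cc1O | intermediate
3 | prenyl bromide (1-bromo-3-methylbut-2-ene) | CC(C)=CCBr | starting material
4 | 2-hydroxy-4-(methoxymethoxy)-6-[(3-methylbut-2-en-1-yl)oxy]benzaldehyde | O=Cc1c(O)cc(OCOC)cc1OCC=C(C)C | intermediate
5 | 2-[(tert-butyldimethylsilyl)oxy]-4-(methoxymethoxy)-6-[(3-methylbut-2-en-1-yl)oxy]benzaldehyde | O=Cc1c(O[Si](C)(C)C(C)(C)C)cc(OCOC)cc1OCC=C(C)C | intermediate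
6 | 2-[(tert-butyldimethylsilyl)oxy]-4-(methoxymethoxy)-5-(2-methylbut-3-en-2-yl)-6-oxocyclohexa-1,3-diene-1-carbaldehyde (ortho-dienone, racemic at C5) | O=CC1=C(O[Si](C)(C)C(C)(C)C)C=C(OCOC)C(C(C)(C)C=C)C1=O | intermediate (not isolated)
7 | 6-[(tert-butyldimethylsilyl)oxy]-2-hydroxy-4-(methoxymethoxy)-3-(2-methylbut-3-en-2-yl)benzaldehyde | O=Cc1c(O)c(C(C)(C)C=C)c(OCOC)cc1O[Si](C)(C)C(C)(C)C | intermediate
8 | 6-[(tert-butyldimethylsilyl)oxy]-2,4-bis(methoxymethoxy)-3-(2-methylbut-3-en-2-yl)benzaldehyde | O=Cc1c(OCOC)c(C(C)(C)C=C)c(OCOC)cc1O[Si](C)(C)C(C)(C)C | intermediate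
9 | 2-hydroxy-4,6-bis(methoxymethoxy)-5-(2-methylbut-3-en-2-yl)benzaldehyde | O=Cc1c(O)cc(OCOC)c(C(C)(C)C=C)c1OCOC | intermediate
10 | eugenol | C=CCc1ccc(O)c(OC)c1 | starting material
11 | 4-allyl-2-methoxy-1-(methoxymethoxy)benzene | C=CCc1ccc(OCOC)c(OC)c1 | intermediate
12 | 3-[3-methoxy-4-(methoxymethoxy)phenyl]propane-1,2-diol (racemic) | OCC(O)Cc1ccc(OCOC)c(OC)c1 | intermediate (not isolated)
13 | 2-[3-methoxy-4-(methoxymethoxy)phenyl]acetaldehyde | O=CCc1ccc(OCOC)c(OC)c1 | intermediate
14 | (E)-2-[3-methoxy-4-(methoxymethoxy)phenyl]ethenyl acetate | CC(=O)O/C=C/c1ccc(OCOC)c(OC)c1 | intermediate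
15 | trimethyl orthoformate | COC(OC)OC | starting material
16 | 2-(dimethoxymethyl)-3,5-bis(methoxymethoxy)-4-(2-methylbut-3-en-2-yl)phenol | COC(OC)c1c(O)cc(OCOC)c(C(C)(C)C=C)c1OCOC | intermediate (not isolated)
17 | 6-(methoxymethylidene)-3,5-bis(methoxymethoxy)-4-(2-methylbut-3-en-2-yl)cyclohexa-2,4-dien-1-one | COC=C1C(=O)C=C(OCOC)C(C(C)(C)C=C)=C1OCOC | intermediate (not isolated)
18 | (2R,3S,4R)-4-methoxy-2-[3-methoxy-4-(methoxymethoxy)phenyl]-5,7-bis(methoxymethoxy)-6-(2-methylbut-3-en-2-yl)-3,4-dihydro-2H-chromen-3-yl acetate (2,3-trans-3,4-trans) | C=CC(C)(C)c1c(OCOC)cc2c(c1OCOC)[C@@H](OC)[C@H](OC(C)=O)[C@@H](c1ccc(OCOC)c(OC)c1)O2 | intermediate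
19 | (2R,3R)-4-hydroxy-4-methoxy-2-[3-methoxy-4-(methoxymethoxy)phenyl]-5,7-bis(methoxymethoxy)-6-(2-methylbut-3-en-2-yl)-3,4-dihydro-2H-chromen-3-yl acetate (C4 undefined) | C=CC(C)(C)c1c(OCOC)cc2c(c1OCOC)C(O)(OC)[C@H](OC(C)=O)[C@@H](c1ccc(OCOC)c(OC)c1)O2 | intermediate (not isolated)
20 | (2R,3R)-2-[3-methoxy-4-(methoxymethoxy)phenyl]-5,7-bis(methoxymethoxy)-6-(2-methylbut-3-en-2-yl)-4-oxo-3,4-dihydro-2H-chromen-3-yl acetate | C=CC(C)(C)c1c(OCOC)cc2c(c1OCOC)C(=O)[C@H](OC(C)=O)[C@@H](c1ccc(OCOC)c(OC)c1)O2 | intermediate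
21 | (2R,3R)-3,5,7-trihydroxy-2-(4-hydroxy-3-methoxyphenyl)-6-(2-methylbut-3-en-2-yl)-2,3-dihydro-4H-chromen-4-one | C=CC(C)(C)c1c(O)cc2c(c1O)C(=O)[C@H](O)[C@@H](c1ccc(O)c(OC)c1)O2 | target

Total step count: 12. Longest linear sequence: 9 steps (steps 1–6, then 10–12); steps 7–9 form the second branch.

Steps most likely to fail

1. Step 10 (the one step beyond known chemistry). Facial discrimination inside the ion pair may be weak, since the enol acetate offers the anion no hydrogen-bond handle. Ionisation and cycloaddition may also be slow, because the doubly alkoxy-stabilised methide is a weak electrophile. The fallback uses known reactions only, sets out from 9 and comes back at 21.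
   - Addition of MeMgBr to 9 (THF, 0 °C) should give 2-(1-hydroxyethyl)-3,5-bis(methoxymethoxy)-4-(2-methylbut-3-en-2-yl)phenol F1.
   - MnO2 in CH2Cl2 then gives 1-[2-hydroxy-4,6-bis(methoxymethoxy)-5-(2-methylbut-3-en-2-yl)phenyl]ethan-1-one F2.
   - Condensation with N,N-dimethylformamide dimethyl acetal (PhMe, 90 °C) gives the enaminone (E)-3-(dimethylamino)-1-[2-hydroxy-4,6-bis(methoxymethoxy)-5-(2-methylbut-3-en-2-yl)phenyl]prop-2-en-1-one F3.
   - On gentle warming with a trace of acetic acid F3 closes, with loss of dimethylamine, to 5,7-bis(methoxymethoxy)-6-(2-methylbut-3-en-2-yl)-4H-chromen-4-one F4.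
   - Asymmetric conjugate addition of purchased [3-methoxy-4-(methoxymethoxy)phenyl]boronic acid F5 sets C2 and gives (2S)-2-[3-methoxy-4-(methoxymethoxy)phenyl]-5,7-bis(methoxymethoxy)-6-(2-methylbut-3-en-2-yl)-2,3-dihydro-4H-chromen-4-one F6. Conditions: Pd(OCOCF3)2, the antipode of 4-tert-butyl-2-(pyridin-2-yl)-4,5-dihydrooxazole that delivers the 2S product, NH4PF6, H2O, ClCH2CH2Cl, 60 °C.
   - In situ silylation (LiN(SiMe3)2, Me3SiCl, THF, −78 °C) gives (2S)-2-[3-methoxy-4-(methoxymethoxy)phenyl]-5,7-bis(methoxymethoxy)-6-(2-methylbut-3-en-2-yl)-4-[(trimethylsilyl)oxy]-2H-chromene F7.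
   - Rubottom oxidation with one equivalent of dimethyldioxirane (acetone, −78 °C) anti to the C2 aryl group, with desilylation on work-up, gives (2R,3R)-3-hydroxy-2-[3-methoxy-4-(methoxymethoxy)phenyl]-5,7-bis(methoxymethoxy)-6-(2-methylbut-3-en-2-yl)-2,3-dihydro-4H-chromen-4-one F8.
   - HCl in MeOH as in step 12 then gives 21.

2. Step 11. Hydride abstraction at C4 may be slow or may compete with abstraction at the C2–H next to ring B, and the oxocarbenium ion may lose H3 to a flav-3-ene enol acetate instead of adding water. The fallback sets out from 18 and comes back at 20. Solvolysis of the C4 methyl ether (camphorsulfonic acid cat., MeCN/H2O, rt) ionises to the same stabilised benzylic cation, and capture by water gives (2R,3S)-4-hydroxy-2-[3-methoxy-4-(methoxymethoxy)phenyl]-5,7-bis(methoxymethoxy)-6-(2-methylbut-3-en-2-yl)-3,4-dihydro-2H-chromen-3-yl acetate F9 as a C4 epimer mixture. Dess–Martin periodinane (NaHCO3, CH2Cl2) then oxidises both epimers to 20.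

3. Step 12. Ester methanolysis may lag behind acetal cleavage, and the long acid exposure could add a freed phenol across the vinyl group of the side chain or erode the C3 centre. The fallback sets out from 18 and comes back at 21. It removes the acetate first, with K2CO3 in MeOH at 0 °C on 18, where no centre is epimerisable, to give (2R,3S,4R)-4-methoxy-2-[3-methoxy-4-(methoxymethoxy)phenyl]-5,7-bis(methoxymethoxy)-6-(2-methylbut-3-en-2-yl)-3,4-dihydro-2H-chromen-3-ol F10. DDQ in CH2Cl2/pH 7 buffer as in step 11 then gives (2R,3R)-3-hydroxy-2-[3-methoxy-4-(methoxymethoxy)phenyl]-5,7-bis(methoxymethoxy)-6-(2-methylbut-3-en-2-yl)-2,3-dihydro-4H-chromen-4-one F8, the compound already met in the fallback to step 10. A brief treatment with HCl in MeOH at rt, which then has only acetals to cleave, gives 21.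

Further compounds
F1 | step 10 | 2-(1-hydroxyethyl)-3,5-bis(methoxymethoxy)-4-(2-methylbut-3-en-2-yl)phenol (racemic carbinol) | CC(O)c1c(O)cc(OCOC)c(C(C)(C)C=C)c1OCOC
F2 | step 10 | 1-[2-hydroxy-4,6-bis(methoxymethoxy)-5-(2-methylbut-3-en-2-yl)phenyl]ethan-1-one | CC(=O)c1c(O)cc(OCOC)c(C(C)(C)C=C)c1OCOC
F3 | step 10 | (E)-3-(dimethylamino)-1-[2-hydroxy-4,6-bis(methoxymethoxy)-5-(2-methylbut-3-en-2-yl)phenyl]prop-2-en-1-one | CN(C)/C=C/C(=O)c1c(O)cc(OCOC)c(C(C)(C)C=C)c1OCOC
F4 | step 10 | 5,7-bis(methoxymethoxy)-6-(2-methylbut-3-en-2-yl)-4H-chromen-4-one | C=CC(C)(C)c1c(OCOC)cc2occc(=O)c2c1OCOC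
F5 | step 10 | [3-methoxy-4-(methoxymethoxy)phenyl]boronic acid | COCOc1ccc(B(O)O)cc1OC
F6 | step 10 | (2S)-2-[3-methoxy-4-(methoxymethoxy)phenyl]-5,7-bis(methoxymethoxy)-6-(2-methylbut-3-en-2-yl)-2,3-dihydro-4H-chromen-4-one | C=CC(C)(C)c1c(OCOC)cc2c(c1OCOC)C(=O)C[C@@H](c1ccc(OCOC)c(OC)c1)O2
F7 | step 10 | (2S)-2-[3-methoxy-4-(methoxymethoxy)phenyl]-5,7-bis(methoxymethoxy)-6-(2-methylbut-3-en-2-yl)-4-[(trimethylsilyl)oxy]-2H-chromene | C=CC(C)(C)c1c(OCOC)cc2c(c1OCOC)C(O[Si](C)(C)C)=C[C@@H](c1ccc(OCOC)c(OC)c1)O2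
F8 | step 10 | (2R,3R)-3-hydroxy-2-[3-methoxy-4-(methoxymethoxy)phenyl]-5,7-bis(methoxymethoxy)-6-(2-methylbut-3-en-2-yl)-2,3-dihydro-4H-chromen-4-one | C=CC(C)(C)c1c(OCOC)cc2c(c1OCOC)C(=O)[C@H](O)[C@@H](c1ccc(OCOC)c(OC)c1)O2
F9 | step 11 | (2R,3S)-4-hydroxy-2-[3-methoxy-4-(methoxymethoxy)phenyl]-5,7-bis(methoxymethoxy)-6-(2-methylbut-3-en-2-yl)-3,4-dihydro-2H-chromen-3-yl acetate (C4 epimer mixture) | C=CC(C)(C)c1c(OCOC)cc2c(c1OCOC)C(O)[C@H](OC(C)=O)[C@@H](c1ccc(OCOC)c(OC)c1)O2
F10 | step 12 | (2R,3S,4R)-4-methoxy-2-[3-methoxy-4-(methoxymethoxy)phenyl]-5,7-bis(methoxymethoxy)-6-(2-methylbut-3-en-2-yl)-3,4-dihydro-2H-chromen-3-ol | C=CC(C)(C)c1c(OCOC)cc2c(c1OCOC)[C@@H](OC)[C@H](O)[C@@H](c1ccc(OCOC)c(OC)c1)O2
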